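## The problem

Compound 19 is a tetrasubstituted benzene with no stereocentre and no second ring: a methyl ester at C1, a free hydroxyl at C2, a methoxy group at C4 and an unbranched icosyl chain at C6, with hydrogen at C3 and C5. The synthesis therefore has only regiochemistry to solve, but it has to solve it twice. First, the ester sits between an oxygen and the long chain, a doubly ortho-flanked position that is awkward to reach by late carboxylation or esterification, the more so as the corresponding 2,4-dihydroxy acid loses CO2 easily. Second, the two phenolic oxygens must be told apart so that O4 alone carries the methyl group; the only built-in handle is the hydrogen bond (or chelate) between O2 and the ester carbonyl. The C20 chain adds no reactivity, but it must be carried from the first step and makes every intermediate waxy and sparingly soluble in polar solvents. The target itself is robust; the sensitive compounds are precursors, namely an alpha-methylene ketone open to conjugate addition and a diazo keto ester. The feature that invites a benzannulation is the alternation around the ring: O2 and O4 are meta, C3 and C5 are unsubstituted, and C1 carries a carbonyl group. This is the pattern obtained when a ketene carbonyl (C4–O), the two carbons of a terminal ynol ether (C3–H, C2–O) and a 1,1-disubstituted vinyl group (C5–H, C6–icosyl) are joined around a ketene alpha-carbon (C1) that bears the ester.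

## Retrosynthesis

**19 from 18 (O2–ethyl bond).** The free 2-hydroxyl is traced back to the ethyl ether 18. An ether on the oxygen ortho to the ester can be removed with BCl3 through a six-membered chelate that the 4-methoxy group cannot form. The forward step must distinguish a chelated ethyl ether from an unchelated methyl ether and leave the methyl ester alone.

**18 from 17 (O4–methyl bond).** Cutting the O4–CH3 bond leads to phenol 17, in which O4 is the only free hydroxyl. Methylation is then unambiguous, which is preferable to sorting two equal hydroxyls or two equal methyl ethers afterwards. The forward reaction is a plain phenol alkylation.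

**17 from 11 and 12 (ring bonds C1–C2, C3–C4, C4–C5).** The benzene ring is opened to diazo keto ester 11 and ethoxyethyne 12.
- In the forward direction 11 loses N2 and rearranges to vinylketene 13. A [2+2] addition of 12 gives cyclobutenone 14, ring opening gives dienylketene 15, and 6-pi closure gives dienone 16, the tautomer of 17.
- This cut builds the ring with all four substituents in place and with O2 and O4 already different (ether against free phenol). Cuts that build the ring first and add the ester or sort the oxygens later lack this.
- The ynol ether is chosen as the ethyl ether because 12 is a stock reagent. A silyl ynol ether with hydrogen on carbon would have to come from an ynolate for which no dependable source exists.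
- The precursors are far simpler: 11 is an acyclic chain and 12 has two carbons.
- The forward reaction must give the [2+2] regiochemistry that puts the ethoxy carbon next to the ester-bearing carbon, and the zwitterionic adduct must close on carbon.

**11 from 10 (C2=N2).** The diazo group is removed to give beta-keto ester 10. Diazo transfer to a doubly activated methylene is the standard entry, and it avoids acylating a diazoalkane with an unsaturated acid chloride, where dipolar cycloaddition to the double bond interferes.

**10 from 6 and 7 (C2–C3 bond).** The keto ester is cut between C2 and C3 into acrylic acid 6 and potassium methyl malonate 7, joined through imidazolide 8 and acylmalonate 9. A neutral magnesium-mediated acylation is preferred to a crossed Claisen condensation, in which an ester enolate would add to the acrylate in conjugate fashion.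

**6 from 4 (exocyclic methylene).** The C=CH2 carbon is removed and a carboxyl group added back, leading through Mannich base 5 to icosylmalonic acid 4. The second carboxyl group activates the alpha position for the Mannich reaction and then leaves as CO2, so no strong base or separate elimination step is needed.

**4 from 1 and 2 (chain attachment).** Diacid 4 comes from diester 3 by saponification, and 3 from dimethyl malonate 1 and 1-bromoicosane 2 by alkylation. Both are stock materials, and the even-numbered C20 bromide supplies the whole chain in one bond.

## Roads not taken

**Alternative 1:** Alder–Rickert route.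
- Cut and key step: the ring is cut at C1–C2 and C5–C6. A Diels–Alder addition of diene A1 to alkynoate A2 gives the bicyclic adduct A3, which expels its two-carbon bridge in a retro-Diels–Alder step and leaves the dimethoxybenzoate A4. One chelation-controlled demethylation at O2 would then give 19.
- Merits: the push-pull polarity of diene and ynoate fixes the regiochemistry, aromatisation is built in, and the reaction type is well established for 6-alkyl resorcylates. The route is convergent and shorter than the chosen one.
- Weak points: a beta-alkyl ynoate is a sluggish dienophile and needs forcing temperatures, at which the electron-rich, acid-sensitive diene can isomerise or aromatise by loss of methanol. A1 is normally handled as an isomer mixture, and A2 requires an odd-numbered C21 alkyne. The two oxygens emerge as identical methyl ethers.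
- Comparison: on step count and on precedent this road is ahead. Its final dealkylation is also the better-documented one, since it removes a methyl instead of an ethyl group. The chosen plan offers in return ring formation near room temperature, a commercial two-carbon partner, and a free 4-hydroxyl, so that the methyl group is placed deliberately and not spared selectively.

**Alternative 2:** Michael–Claisen annulation.
- Cut and key step: the ring is cut at C1–C6 and C2–C3. The enolate of malonate 1 adds to enone A5, and the methyl ketone enolate then closes onto a malonate ester to give the dihydroresorcinol A6. Dehydrogenation would lead to resorcylate A8 (the key product of Alternative 3), and O4-methylation to 19.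
- Merits: cheap reagents, no photochemistry, no diazo compound, easy to scale, and a key step with broad precedent.
- Weak points: A6 is two oxidation levels below the arene. The usual halogenative aromatisations tend to halogenate the electron-rich ring at C3 or C5 as well, which then calls for a reductive clean-up. A5 needs a C21 aldehyde that is not a common stock item.
- Comparison: step count is similar to or slightly better than the chosen route, and the reliability of the ring closure is better. The chosen plan reaches the aromatic oxidation level directly and needs no oxidation on a phenolic ring, at the price of a photochemical step on a substrate class that is not yet established.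

**Alternative 3:** Biomimetic aldol folding.
- Cut and key step: the ring is cut at C1–C6 only. The C2 methylene of the triketo ester A7 adds to the C7 ketone, and dehydration and enolisation give A8. Selective O4-methylation then gives 19.
- Merits: one ring bond, no oxidation-state change, and a product one step from the target. The chelation-controlled monomethylation of such resorcylates is textbook chemistry.
- Weak points: A7 cannot be stored and must be carried in masked form. Its assembly needs strongly basic polyanion or dioxinone chemistry and a C21 acyl donor. The chain can also fold by Claisen closure or lactonisation (to pyrones or acylphloroglucinols), so the outcome depends on the cyclisation medium.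
- Comparison: overall length is comparable, and the closing aldol step has better precedent than the chosen key step. In the chosen plan the ring-closure regiochemistry follows from the polarity of two small, stable components and not from the folding of a labile polyketone. The chosen plan has the less proven key step, and this is a real cost.

Key step: step 6

Remark on the chemistry: the target has no stereocentre; the stereocentres of intermediates 9 and 14 are formed racemic and are destroyed within the same step.

## Route

Step 1
Reactants: 1 dimethyl malonate (dimethyl propanedioate); 2 1-bromoicosane
Product: 3 dimethyl 2-icosylpropanedioate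
Conditions: NaOMe, MeOH/THF, reflux (1 in excess)
Reagents that add atoms: none
Why: Malonic ester alkylation (SN2) of the sodium enolate of 1 with a primary bromide; an excess of 1 suppresses dialkylation and the matching alkoxide avoids transesterification.

Step 2
Reactants: 3 dimethyl 2-icosylpropanedioate
Product: 4 2-icosylpropanedioic acid
Conditions: KOH, EtOH/H2O, reflux; then aq. HCl, 0 °C
Reagents that add atoms: potassium hydroxide, [K+].[OH-]
Why: Saponification of both methyl esters; cold acidification keeps the malonic acid from decarboxylating before the next step, which needs both carboxyl groups.

Step 3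
Reactants: 4 2-icosylpropanedioic acid
Product: 6 2-methylidenedocosanoic acid, via Mannich base 5 (not isolated)
Conditions: (CH2O)n, Et2NH, EtOAc, reflux
Reagents that add atoms: formaldehyde (used as paraformaldehyde), C=O
Why: Mannich reaction at the malonic alpha-carbon followed by decarboxylative elimination of the amine, the classical route to 2-substituted acrylic acids; the second carboxyl group activates and then leaves as CO2.

Step 4
Reactants: 6 2-methylidenedocosanoic acid; 7 potassium 3-methoxy-3-oxopropanoate (potassium methyl malonate)
Product: 10 methyl 4-methylidene-3-oxotetracosanoate, via acyl imidazolide 8 (not isolated), via acylmalonic half ester 9 (not isolated)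
Conditions: CDI, THF, rt; then 7, MgCl2, THF, rt → 50 °C; 1 M HCl
Reagents that add atoms: none
Why: Masamune–Brooks homologation: the acyl imidazolide is C-acylated by the magnesium enolate of the malonate half ester under neutral conditions and the acylmalonate loses CO2 on acidification. The alpha-alkyl group slows conjugate addition to the acrylate unit.

Step 5
Reactants: 10 methyl 4-methylidene-3-oxotetracosanoate
Product: 11 methyl 2-diazo-4-methylidene-3-oxotetracosanoate
Conditions: p-ABSA, Et3N, MeCN, 0 °C → rt
Reagents that add atoms: 4-acetamidobenzenesulfonyl azide (p-ABSA), CC(=O)Nc1ccc(cc1)S(=O)(=O)N=[N+]=[N-]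
Why: Regitz diazo transfer to the methylene between ketone and ester; the enolate attacks the terminal nitrogen of the sulfonyl azide and the sulfonamide is expelled.

Step 6
Reactants: 11 methyl 2-diazo-4-methylidene-3-oxotetracosanoate; 12 ethoxyethyne
Product: 17 methyl 2-ethoxy-4-hydroxy-6-icosylbenzoate, via vinylketene 13 (not isolated), via cyclobutenone 14 (not isolated), via dienylketene 15 (not isolated), via cyclohexadienone 16 (not isolated)
Conditions: 12 (3 equiv, hexane solution), hν (254 nm, quartz), ClCH2CH2Cl, rt; then concentrate, PhMe, 80 °C
Reagents that add atoms: none
Why: Proposed new method: the Danheiser benzannulation in its photochemical Wolff variant is established for alpha-diazo ketones with alkoxy- and siloxyalkynes, and that is the closest known reaction type; an alpha-diazo beta-keto ester, which gives an ester-substituted vinylketene, has not been shown in it. Irradiation expels N2 from 11 and the 1-icosylvinyl group migrates from the ketone carbon to the carbene carbon (migration from the ketone side, not of the ester alkoxy group, is the rule for diazo keto esters), giving vinylketene 13. The nucleophilic CH carbon of 12 attacks the electrophilic ketene carbonyl carbon and the ethoxy-stabilised cation collapses on the malonate-type carbon; this [2+2] closure of the four-membered ring forms C3–C4 and C1–C2 and gives 14. Conrotatory 4-pi opening of 14, thermal or light-assisted, cleaves the former ketene C=C sigma bond to dienylketene 15, and a disrotatory 6-pi electrocyclisation closes the six-membered ring at C4–C5 to dienone 16, which tautomerises to phenol 17. The step needs the [2+2] regiochemistry, which is fixed by the opposed polarity of the ynol ether and the ketene and places the ethoxy carbon next to the ester-bearing carbon. It also needs carbon closure of the zwitterion in preference to closure through the ester oxygen; an ester carbonyl is a much poorer heterodiene terminus than a ketone carbonyl, which should favour the cyclobutenone. The Z geometry of 15 needed for ring closure is reached because the ring opening is reversible. No stereocentre is formed in the product, and the quaternary centre of 14 is lost on ring opening.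

Step 7
Reactants: 17 methyl 2-ethoxy-4-hydroxy-6-icosylbenzoate
Product: 18 methyl 2-ethoxy-6-icosyl-4-methoxybenzoate
Conditions: MeI, K2CO3, acetone, reflux
Reagents that add atoms: iodomethane, CI
Why: Williamson methylation of the only free phenol, whose acidity is raised by the para ester; the aryl ethyl ether and the hindered methyl ester are inert to K2CO3.

Step 8
Reactants: 18 methyl 2-ethoxy-6-icosyl-4-methoxybenzoate
Product: 19 methyl 2-hydroxy-6-icosyl-4-methoxybenzoate
Conditions: BCl3, CH2Cl2, −78 → 0 °C; then H2O
Reagents that add atoms: none
Why: Chelation-controlled ether cleavage: BCl3 bridges the ester carbonyl and the ortho ethoxy oxygen in a six-membered chelate and chloride removes the ethyl group. The unchelated 4-methoxy group and the methyl ester should be left, and hydrolysis of the aryloxyborane gives the hydrogen-bonded phenol.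

## Compound list

1 | dimethyl malonate (dimethyl propanedioate) | COC(=O)CC(=O)OC | starting material
2 | 1-bromoicosane | CCCCCCCCCCCCCCCCCCCCBr | starting material
3 | dimethyl 2-icosylpropanedioate | CCCCCCCCCCCCCCCCCCCCC(C(=O)OC)C(=O)OC | intermediate
4 | 2-icosylpropanedioic acid | CCCCCCCCCCCCCCCCCCCCC(C(=O)O)C(=O)O | intermediate
5 | 2-[(diethylamino)methyl]-2-icosylpropanedioic acid (Mannich base, not isolated) | CCCCCCCCCCCCCCCCCCCCC(CN(CC)CC)(C(=O)O)C(=O)O | intermediate
6 | 2-methylidenedocosanoic acid | CCCCCCCCCCCCCCCCCCCCC(=C)C(=O)O | intermediate
7 | potassium 3-methoxy-3-oxopropanoate (potassium methyl malonate) | COC(=O)CC(=O)[O-].[K+] | starting material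
8 | 1-(1H-imidazol-1-yl)-2-methylidenedocosan-1-one (acyl imidazolide, not isolated) | CCCCCCCCCCCCCCCCCCCCC(=C)C(=O)n1ccnc1 | intermediate
9 | 2-(methoxycarbonyl)-4-methylidene-3-oxotetracosanoic acid (racemic, formed as its magnesium salt, not isolated) | CCCCCCCCCCCCCCCCCCCCC(=C)C(=O)C(C(=O)O)C(=O)OC | intermediate
10 | methyl 4-methylidene-3-oxotetracosanoate | CCCCCCCCCCCCCCCCCCCCC(=C)C(=O)CC(=O)OC | intermediate
11 | methyl 2-diazo-4-methylidene-3-oxotetracosanoate | CCCCCCCCCCCCCCCCCCCCC(=C)C(=O)C(=[N+]=[N-])C(=O)OC | intermediate
12 | ethoxyethyne | C#COCC | starting material
13 | methyl 3-methylidene-2-(oxomethylidene)tricosanoate (vinylketene, not isolated) | CCCCCCCCCCCCCCCCCCCCC(=C)C(=C=O)C(=O)OC | intermediate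
14 | methyl 1-(docos-1-en-2-yl)-2-ethoxy-4-oxocyclobut-2-ene-1-carboxylate (racemic, not isolated) | CCCCCCCCCCCCCCCCCCCCC(=C)C1(C(=O)OC)C(=O)C=C1OCC | intermediate
15 | methyl (2Z)-2-(docos-1-en-2-yl)-3-ethoxy-5-oxopenta-2,4-dienoate (dienylketene, not isolated) | CCCCCCCCCCCCCCCCCCCCC(=C)/C(C(=O)OC)=C(\C=C=O)OCC | intermediate
16 | methyl 6-ethoxy-2-icosyl-4-oxocyclohexa-1,5-diene-1-carboxylate (not isolated) | CCCCCCCCCCCCCCCCCCCCC1=C(C(=O)OC)C(OCC)=CC(=O)C1 | intermediate
17 | methyl 2-ethoxy-4-hydroxy-6-icosylbenzoate | CCCCCCCCCCCCCCCCCCCCc1cc(O)cc(OCC)c1C(=O)OC | intermediate
18 | methyl 2-ethoxy-6-icosyl-4-methoxybenzoate | CCCCCCCCCCCCCCCCCCCCc1cc(OC)cc(OCC)c1C(=O)OC | intermediate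
19 | methyl 2-hydroxy-6-icosyl-4-methoxybenzoate | CCCCCCCCCCCCCCCCCCCCc1cc(OC)cc(O)c1C(=O)OC | target

## Step count and uncertain steps

Total step count: 8. Longest linear sequence: 8 steps (the route is linear; 7 and 12 are purchased).

**Step 6 (key step, the only step that bears the label).**
- What may go wrong: the zwitterion formed from the ketene and the ynol ether may close through the ester oxygen, or through the vinyl terminus in a formal [4+2] addition that would exchange the positions of the ether and the free hydroxyl. The very electrophilic ketene may acylate the phenol that has already formed. The Wolff rearrangement of the doubly stabilised diazo compound may be slow enough for other carbene reactions to compete.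
- Fallback (known chemistry), from 6 back to 19: the ring is built without the ester, on the established diazo ketone substrate class, and the carboxyl group is added afterwards.
  - Acid 6 with MeLi (2 equiv) should give 3-methylidenetricosan-2-one F1.
  - Detrifluoroacetylative diazo transfer (LiN(SiMe3)2, 2,2,2-trifluoroethyl trifluoroacetate, then mesyl azide, Et3N, water) should give 1-diazo-3-methylidenetricosan-2-one F2.
  - Irradiation of F2 with 12 and heating should give 3-ethoxy-5-icosylphenol F3; here both modes of ring closure lead to the same compound.
  - BBr3 should cleave the ether to 5-icosylbenzene-1,3-diol F4.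
  - Carboxylation with MeOMgOCO2Me in DMF at 120 °C, the standard method for 5-alkylresorcinols, should give 2,4-dihydroxy-6-icosylbenzoic acid F5.
  - MeI (2 equiv) and K2CO3 in acetone should methylate the carboxylate and O4 and spare the chelated 2-hydroxyl, giving 19.

**Step 5.**
- What may go wrong: under Et3N the keto ester enolate may add in conjugate fashion to the alpha-methylene ketone of a second molecule faster than it reacts with the sulfonyl azide, leading to oligomerisation.
- Fallback, from 6 back to 11: the ketone is unveiled only after the diazo group is in place.
  - LiAlH4 reduction of 6 should give 2-methylidenedocosan-1-ol F6.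
  - MnO2 oxidation should give 2-methylidenedocosanal F7.
  - DBU-catalysed aldol-type addition of methyl diazoacetate should give racemic methyl 2-diazo-3-hydroxy-4-methylidenetetracosanoate F8.
  - IBX in DMSO should oxidise F8 to 11.

**Step 4.**
- What may go wrong: liberated imidazole or the malonate nucleophile may add to the acrylate double bond, and the reactive enone product may polymerise during the warm acylation.
- Fallback, from 6 back to 10: the C–C bond is made on Meldrum's acid and the ester by trapping an acylketene.
  - Oxalyl chloride with catalytic DMF should give 2-methylidenedocosanoyl chloride F9.
  - Meldrum's acid and pyridine should give 5-(1-hydroxy-2-methylidenedocosylidene)-2,2-dimethyl-1,3-dioxane-4,6-dione F10.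
  - Heating F10 in methanol should give 10 with loss of acetone and CO2.

**Step 8.**
- What may go wrong: chloride attack on the ethyl group of the chelate may be slow, and under the longer or warmer conditions then needed, demethylation at O4 may begin.
- Fallback, from 17 back to 19: the order is inverted so that no ether has to be distinguished from another.
  - BCl3 on 17 should give methyl 2,4-dihydroxy-6-icosylbenzoate F11.
  - MeI (about 1 equiv) and K2CO3 in acetone should then methylate only the non-chelated 4-hydroxyl and give 19.

## Further compounds

F1 | step 6 | 3-methylidenetricosan-2-one | CCCCCCCCCCCCCCCCCCCCC(=C)C(C)=O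
F2 | step 6 | 1-diazo-3-methylidenetricosan-2-one | CCCCCCCCCCCCCCCCCCCCC(=C)C(=O)C=[N+]=[N-]
F3 | step 6 | 3-ethoxy-5-icosylphenol | CCCCCCCCCCCCCCCCCCCCc1cc(O)cc(OCC)c1
F4 | step 6 | 5-icosylbenzene-1,3-diol | CCCCCCCCCCCCCCCCCCCCc1cc(O)cc(O)c1
F5 | step 6 | 2,4-dihydroxy-6-icosylbenzoic acid | CCCCCCCCCCCCCCCCCCCCc1cc(O)cc(O)c1C(=O)O
F6 | step 5 | 2-methylidenedocosan-1-ol | CCCCCCCCCCCCCCCCCCCCC(=C)CO
F7 | step 5 | 2-methylidenedocosanal | CCCCCCCCCCCCCCCCCCCCC(=C)C=O
F8 | step 5 | methyl 2-diazo-3-hydroxy-4-methylidenetetracosanoate (racemic) | CCCCCCCCCCCCCCCCCCCCC(=C)C(O)C(=[N+]=[N-])C(=O)OC
F9 | step 4 | 2-methylidenedocosanoyl chloride | CCCCCCCCCCCCCCCCCCCCC(=C)C(Cl)=O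
F10 | step 4 | 5-(1-hydroxy-2-methylidenedocosylidene)-2,2-dimethyl-1,3-dioxane-4,6-dione | CCCCCCCCCCCCCCCCCCCCC(=C)C(O)=C1C(=O)OC(C)(C)OC1=O
F11 | step 8 | methyl 2,4-dihydroxy-6-icosylbenzoate | CCCCCCCCCCCCCCCCCCCCc1cc(O)cc(O)c1C(=O)OC
A1 | alternative 1 | 1,3-dimethoxycyclohexa-1,3-diene | COC1=CC(OC)=CCC1
A2 | alternative 1 | methyl tricos-2-ynoate | CCCCCCCCCCCCCCCCCCCCC#CC(=O)OC
A3 | alternative 1 | methyl 3-icosyl-1,5-dimethoxybicyclo[2.2.2]octa-2,5-diene-2-carboxylate (racemic) | CCCCCCCCCCCCCCCCCCCCC1=C(C(=O)OC)C2(OC)CCC1C(OC)=C2
A4 | alternative 1 | methyl 2,4-dimethoxy-6-icosylbenzoate | CCCCCCCCCCCCCCCCCCCCc1cc(OC)cc(OC)c1C(=O)OC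
A5 | alternative 2 | (E)-tetracos-3-en-2-one | CCCCCCCCCCCCCCCCCCCC/C=C/C(C)=O
A6 | alternative 2 | methyl 6-icosyl-2,4-dioxocyclohexane-1-carboxylate (racemic) | CCCCCCCCCCCCCCCCCCCCC1CC(=O)CC(=O)C1C(=O)OC
A7 | alternative 3 | methyl 3,5,7-trioxoheptacosanoate | CCCCCCCCCCCCCCCCCCCCC(=O)CC(=O)CC(=O)CC(=O)OC
A8 | alternative 3 | methyl 2,4-dihydroxy-6-icosylbenzoate | CCCCCCCCCCCCCCCCCCCCc1cc(O)cc(O)c1C(=O)OC
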